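**Plan**

- Numbering: ring A is the 3,5-dibromo-2-methoxyphenyl unit; ring B carries the ring A oxygen on C1', OH on C2', H on C3' and Br on C4'–C6'.
- Enabling feature: ring B has four contiguous carbons (C3'–C6') that bear or can bear bromine, next to the two adjacent oxygenated carbons C1' and C2'. This maps onto a tetrabrominated four-carbon diene plus a two-carbon dienophile that already holds both oxygens.
- Retrosynthesis: C3'–H goes back to C3'–Br (symmetric tetrabromo ring). Ring B is then cut at C1'–C6' and C2'–C3' ([4+2], SO2 extrusion) into tetrabromothiophene 1,1-dioxide and an aryloxyketene bis(silyl) acetal. The acetal is cut at O–CH2 into the ring A phenol and bromoacetic acid, and the phenol comes from 3,5-dibromosalicylaldehyde.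
- Forward: ring A is bought with both bromines in place and the acetic acid chain is attached to its oxygen. Ring B is built last by cycloaddition, SO2 loss and aromatization, and the C3' bromine is then removed by acetal-directed Br/Mg exchange.
- Stereochemistry: none has to be set.

Key step: step 6

Remark: the target SMILES has no stereocentre and the diaryl ether axis is not expected to be configurationally stable, so the target is treated as one achiral compound.

**Route**

Step 1
Reactants: 1 3,5-dibromo-2-hydroxybenzaldehyde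
Product: 2 3,5-dibromo-2-methoxybenzaldehyde
Conditions: MeI, K2CO3, DMF, 25 °C
Reagents that add atoms: iodomethane, CI
Why: Williamson O-methylation of an acidic phenol; the aldehyde and aryl bromides are inert to carbonate and methyl iodide.

Step 2
Reactants: 2 3,5-dibromo-2-methoxybenzaldehyde
Product: 4 3,5-dibromo-2-methoxyphenol, via aryl formate 3 (not isolated)
Conditions: mCPBA, CH2Cl2, 40 °C; then MeOH, cat. Et3N, 25 °C
Reagents that add atoms: 3-chloroperoxybenzoic acid (mCPBA), O=C(OO)c1cccc(Cl)c1
Why: Baeyer–Villiger (Dakin-type) oxidation in which the ortho-methoxyaryl group should migrate in preference to hydrogen, giving formate 3, which methanol cleaves to the phenol.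

Step 3
Reactants: 4 3,5-dibromo-2-methoxyphenol; 5 bromoacetic acid
Product: 6 2-(3,5-dibromo-2-methoxyphenoxy)acetic acid
Conditions: NaOH, H2O, 80 °C; then aq. HCl
Reagents that add atoms: none
Why: Williamson ether synthesis (SN2 of the phenoxide on bromoacetate), the classical aryloxyacetic acid preparation; the ether oxygen is attached at an sp3 carbon, so no hindered aryl–oxygen coupling is needed.

Step 4
Reactants: 6 2-(3,5-dibromo-2-methoxyphenoxy)acetic acid
Product: 8 2-(3,5-dibromo-2-methoxyphenoxy)-1,1-bis(trimethylsilyloxy)ethene, via trimethylsilyl ester 7 (not isolated)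
Conditions: HMDS, toluene, 80 °C, then evaporate; LiHMDS, THF, −78 °C; TMSCl, −78 → 25 °C; filtered under argon and used crude
Reagents that add atoms: hexamethyldisilazane, C[Si](C)(C)N[Si](C)(C)C; chlorotrimethylsilane, C[Si](C)(C)Cl
Why: Silyl ester formation followed by enolization and O-silylation (silyl ketene acetal synthesis); LiHMDS removes the α-hydrogen activated by the ester and the aryloxy group but is too weak to metallate the ring or attack C–Br, and the chlorosilane traps the enolate on oxygen.

Step 5
Reactants: 9 tetrabromothiophene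
Product: 10 tetrabromothiophene 1,1-dioxide
Conditions: CF3CO3H (from (CF3CO)2O and conc. H2O2), CH2Cl2, 0 → 25 °C
Reagents that add atoms: trifluoroperacetic acid, OOC(=O)C(F)(F)F (generated in situ from hydrogen peroxide, OO, and trifluoroacetic anhydride, O=C(OC(=O)C(F)(F)F)C(F)(F)F)
Why: Electrophilic S-oxidation by a strong peracid, the established way to tetrahalothiophene 1,1-dioxides; the four bromines should keep the sulfone from dimerizing.

Step 6
Reactants: 8 2-(3,5-dibromo-2-methoxyphenoxy)-1,1-bis(trimethylsilyloxy)ethene; 10 tetrabromothiophene 1,1-dioxide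
Product: 13 2,3,4,5-tetrabromo-6-(3,5-dibromo-2-methoxyphenoxy)phenol, via bridged sulfone cycloadduct 11 (not isolated), via cyclohexadiene bis(silyl) ketal 12 (not isolated)
Conditions: 8 (1.5 equiv), toluene, 25 → 80 °C; then 1 M HCl, THF, 25 °C
Reagents that add atoms: none
Why: The perbrominated sulfone is a low-LUMO diene and the ketene acetal a high-HOMO dienophile, so a polar, asynchronous inverse-electron-demand [4+2] cycloaddition should join the aryloxy-bearing carbon to one α-carbon of the sulfone (C1'–C6') and the bis(silyloxy) carbon to the other (C2'–C3'), giving bridged sulfone 11. Cheletropic loss of SO2 from 11 should give cyclohexadiene 12, and acid hydrolysis of its bis(silyl) ketal to the 2,4-dienone followed by enolization (overall loss of hexamethyldisiloxane) should deliver phenol 13. The closest known reaction type is the cycloaddition of tetrahalothiophene 1,1-dioxides to electron-rich alkenes with SO2 extrusion and elimination to tetrahalobenzenes. Ring B is closed as a six-membered carbocycle by intermolecular [4+2] cycloaddition, and the sp3 centres of 11 and 12 are transient, so no stereocentre survives. No regiochemical question arises because the diene has a mirror plane through sulfur and both orientations give the same adduct. The step needs the aryloxy group to be retained on aromatization, and this is secured because the only ring hydrogen sits on the aryloxy-bearing carbon while the leaving groups on the neighbouring carbon are the silyloxy groups, so the aryl oxide has no β-hydrogen for its own elimination.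

Step 7
Reactants: 13 2,3,4,5-tetrabromo-6-(3,5-dibromo-2-methoxyphenoxy)phenol
Product: 14 1,2,3,4-tetrabromo-5-(3,5-dibromo-2-methoxyphenoxy)-6-(methoxymethoxy)benzene
Conditions: NaH, THF/DMF, 0 °C; MOMCl, 0 → 25 °C
Reagents that add atoms: chloromethyl methyl ether, COCCl
Why: O-alkylation of the fully ionized, acidic polybromophenoxide with a reactive α-chloro ether (acetal protection); it installs the chelating group needed for the next step.

Step 8
Reactants: 14 1,2,3,4-tetrabromo-5-(3,5-dibromo-2-methoxyphenoxy)-6-(methoxymethoxy)benzene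
Product: 16 1,2,3-tribromo-4-(3,5-dibromo-2-methoxyphenoxy)-5-(methoxymethoxy)benzene, via C3' arylmagnesium chloride 15 (not isolated)
Conditions: i-PrMgCl·LiCl (1.05 equiv), THF, −40 °C; then MeOH, −40 → 25 °C
Reagents that add atoms: none
Why: Regioselective bromine–magnesium exchange: the acetal oxygens of the methoxymethyl ether pre-coordinate the turbo-Grignard reagent and stabilize the C3' arylmagnesium 15 on the most electron-poor ring, so exchange should occur next to the acetal and not next to the weakly basic, shielded diaryl ether oxygen or on ring A, and cold protonation should precede any aryne-forming loss of magnesium halide.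

Step 9
Reactants: 16 1,2,3-tribromo-4-(3,5-dibromo-2-methoxyphenoxy)-5-(methoxymethoxy)benzene
Product: 17 3,4,5-tribromo-2-(3,5-dibromo-2-methoxyphenoxy)phenol (target)
Conditions: HCl, MeOH/THF, 50 °C
Reagents that add atoms: none
Why: Acid-catalysed acetal cleavage (transacetalization to dimethoxymethane); the aryl methyl ether, the diaryl ether and the aryl bromides are stable to methanolic HCl.

**Compound list**

1 | 3,5-dibromo-2-hydroxybenzaldehyde (3,5-dibromosalicylaldehyde) | O=Cc1cc(Br)cc(Br)c1O | starting material
2 | 3,5-dibromo-2-methoxybenzaldehyde | COc1c(Br)cc(Br)cc1C=O | intermediate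
3 | 3,5-dibromo-2-methoxyphenyl formate | COc1c(Br)cc(Br)cc1OC=O | intermediate (not isolated)
4 | 3,5-dibromo-2-methoxyphenol | COc1c(Br)cc(Br)cc1O | intermediate
5 | bromoacetic acid | OC(=O)CBr | starting material
6 | 2-(3,5-dibromo-2-methoxyphenoxy)acetic acid | COc1c(Br)cc(Br)cc1OCC(=O)O | intermediate
7 | trimethylsilyl 2-(3,5-dibromo-2-methoxyphenoxy)acetate | COc1c(Br)cc(Br)cc1OCC(=O)O[Si](C)(C)C | intermediate (not isolated)
8 | 2-(3,5-dibromo-2-methoxyphenoxy)-1,1-bis(trimethylsilyloxy)ethene | COc1c(Br)cc(Br)cc1OC=C(O[Si](C)(C)C)O[Si](C)(C)C | intermediate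
9 | tetrabromothiophene | Brc1sc(Br)c(Br)c1Br | starting material
10 | tetrabromothiophene 1,1-dioxide | O=S1(=O)C(Br)=C(Br)C(Br)=C1Br | intermediate
11 | 1,2,3,4-tetrabromo-5-(3,5-dibromo-2-methoxyphenoxy)-6,6-bis(trimethylsilyloxy)-7-thiabicyclo[2.2.1]hept-2-ene 7,7-dioxide (racemic, configuration not defined, lost on aromatization) | COc1c(Br)cc(Br)cc1OC1C(O[Si](C)(C)C)(O[Si](C)(C)C)C2(Br)C(Br)=C(Br)C1(Br)S2(=O)=O | intermediate (not isolated)
12 | 1,2,3,4-tetrabromo-5-(3,5-dibromo-2-methoxyphenoxy)-6,6-bis(trimethylsilyloxy)cyclohexa-1,3-diene (racemic) | COc1c(Br)cc(Br)cc1OC1C(Br)=C(Br)C(Br)=C(Br)C1(O[Si](C)(C)C)O[Si](C)(C)C | intermediate (not isolated)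
13 | 2,3,4,5-tetrabromo-6-(3,5-dibromo-2-methoxyphenoxy)phenol | COc1c(Br)cc(Br)cc1Oc1c(O)c(Br)c(Br)c(Br)c1Br | intermediate
14 | 1,2,3,4-tetrabromo-5-(3,5-dibromo-2-methoxyphenoxy)-6-(methoxymethoxy)benzene | COCOc1c(Br)c(Br)c(Br)c(Br)c1Oc1cc(Br)cc(Br)c1OC | intermediate
15 | [2,3,4-tribromo-5-(3,5-dibromo-2-methoxyphenoxy)-6-(methoxymethoxy)phenyl]magnesium chloride | COCOc1c([Mg]Cl)c(Br)c(Br)c(Br)c1Oc1cc(Br)cc(Br)c1OC | intermediate (not isolated)
16 | 1,2,3-tribromo-4-(3,5-dibromo-2-methoxyphenoxy)-5-(methoxymethoxy)benzene | COCOc1cc(Br)c(Br)c(Br)c1Oc1cc(Br)cc(Br)c1OC | intermediate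
17 | 3,4,5-tribromo-2-(3,5-dibromo-2-methoxyphenoxy)phenol | COc1c(Br)cc(Br)cc1Oc1c(O)cc(Br)c(Br)c1Br | target

**Step count and risks**

Total steps: 9. Longest linear sequence: 8 (steps 1–4 and 6–9 from compound 1; step 5 is a one-step side branch).

Steps most likely to fail:

1. Step 6. The bis(trimethylsilyl) ketene acetal may be protodesilylated before it reacts, or may add to the sulfone in a conjugate (Mukaiyama–Michael) fashion with silyl transfer instead of closing the ring. The fallback sets out from phenol 4 and returns at phenol 13. Alkylation of 4 with tert-butyl bromoacetate (K2CO3, acetone) should give tert-butyl 2-(3,5-dibromo-2-methoxyphenoxy)acetate F1. LiHMDS and TBSCl (THF/DMPU, −78 °C) should convert it into the isolable mixed ketene acetal 1-tert-butoxy-1-(tert-butyldimethylsilyloxy)-2-(3,5-dibromo-2-methoxyphenoxy)ethene F2, which is far less prone to hydrolysis and silyl transfer. Heating F2 with 10 in toluene should give the bridged sulfone adduct F3 and, after SO2 loss, the cyclohexadiene mixed ketal F4. Aqueous trifluoroacetic acid should then hydrolyse the ketal (and cleave any aryl tert-butyl or aryl silyl ether formed by direct elimination) to give 13.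

2. Step 8. The exchange may show poor site selectivity, occurring at C6' next to the diaryl ether oxygen, on ring A next to the methoxy group, or twice. The fallback sets out from thiophene 9 and ketene acetal 8 and returns at target 17, using a carboxylate as a traceless C3' substituent that also fixes the orientation of the cycloaddition.
   - α-Selective Br/Li exchange of 9 (n-BuLi, THF, −78 °C) should give (3,4,5-tribromothiophen-2-yl)lithium F5, which methyl chloroformate traps as methyl 3,4,5-tribromothiophene-2-carboxylate F6.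
   - Peracid oxidation should give its 1,1-dioxide F7.
   - In the cycloaddition with 8, the nucleophilic aryloxy-bearing carbon should attack the α-carbon remote from the ester (vinylogous conjugate addition, as in salicylate syntheses from ester-substituted electron-poor dienes and ketene acetals). This should give bridged adduct F8, then cyclohexadiene F9 by SO2 loss, then on acidic work-up methyl 2,3,4-tribromo-5-(3,5-dibromo-2-methoxyphenoxy)-6-hydroxybenzoate F10.
   - Saponification (LiOH, aq. THF, 60 °C) should give 2,3,4-tribromo-5-(3,5-dibromo-2-methoxyphenoxy)-6-hydroxybenzoic acid F11.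
   - Silver-catalysed protodecarboxylation of this di-ortho-substituted acid (cat. Ag2CO3, AcOH, DMSO, 120 °C) should leave hydrogen at C3' and give 17 without any protection or exchange step.

3. Step 5. Oxidation of the electron-poor thiophene may stall at the sulfoxide, which can dimerize, or bromine may be lost oxidatively. The fallback sets out from 9 and returns at 10. Double Br/Li exchange (2 equiv n-BuLi, THF, −78 °C) should give 3,4-dibromo-2,5-dilithiothiophene F12, which TMSCl silylates to 3,4-dibromo-2,5-bis(trimethylsilyl)thiophene F13. This more electron-rich thiophene should be oxidized by mCPBA to 3,4-dibromo-2,5-bis(trimethylsilyl)thiophene 1,1-dioxide F14. Ipso-bromodesilylation of both vinylsilane positions (Br2, AgBF4, CH2Cl2) should then give 10.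

Further compounds
F1 | step 6 | tert-butyl 2-(3,5-dibromo-2-methoxyphenoxy)acetate | COc1c(Br)cc(Br)cc1OCC(=O)OC(C)(C)C
F2 | step 6 | 1-tert-butoxy-1-(tert-butyldimethylsilyloxy)-2-(3,5-dibromo-2-methoxyphenoxy)ethene (alkene geometry not defined) | COc1c(Br)cc(Br)cc1OC=C(OC(C)(C)C)O[Si](C)(C)C(C)(C)C
F3 | step 6 | 1,2,3,4-tetrabromo-6-tert-butoxy-6-(tert-butyldimethylsilyloxy)-5-(3,5-dibromo-2-methoxyphenoxy)-7-thiabicyclo[2.2.1]hept-2-ene 7,7-dioxide (racemic, configuration not defined) | COc1c(Br)cc(Br)cc1OC1C(OC(C)(C)C)(O[Si](C)(C)C(C)(C)C)C2(Br)C(Br)=C(Br)C1(Br)S2(=O)=O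
F4 | step 6 | 1,2,3,4-tetrabromo-6-tert-butoxy-6-(tert-butyldimethylsilyloxy)-5-(3,5-dibromo-2-methoxyphenoxy)cyclohexa-1,3-diene (racemic, configuration not defined) | COc1c(Br)cc(Br)cc1OC1C(Br)=C(Br)C(Br)=C(Br)C1(OC(C)(C)C)O[Si](C)(C)C(C)(C)C
F5 | step 8 | (3,4,5-tribromothiophen-2-yl)lithium | [Li]c1sc(Br)c(Br)c1Br
F6 | step 8 | methyl 3,4,5-tribromothiophene-2-carboxylate | COC(=O)c1sc(Br)c(Br)c1Br
F7 | step 8 | methyl 3,4,5-tribromothiophene-2-carboxylate 1,1-dioxide | COC(=O)C1=C(Br)C(Br)=C(Br)S1(=O)=O
F8 | step 8 | methyl 2,3,4-tribromo-5-(3,5-dibromo-2-methoxyphenoxy)-6,6-bis(trimethylsilyloxy)-7-thiabicyclo[2.2.1]hept-2-ene-1-carboxylate 7,7-dioxide (racemic, configuration not defined) | COc1c(Br)cc(Br)cc1OC1C(O[Si](C)(C)C)(O[Si](C)(C)C)C2(C(=O)OC)C(Br)=C(Br)C1(Br)S2(=O)=O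
F9 | step 8 | methyl 2,3,4-tribromo-5-(3,5-dibromo-2-methoxyphenoxy)-6,6-bis(trimethylsilyloxy)cyclohexa-1,3-diene-1-carboxylate (racemic) | COc1c(Br)cc(Br)cc1OC1C(Br)=C(Br)C(Br)=C(C(=O)OC)C1(O[Si](C)(C)C)O[Si](C)(C)C
F10 | step 8 | methyl 2,3,4-tribromo-5-(3,5-dibromo-2-methoxyphenoxy)-6-hydroxybenzoate | COC(=O)c1c(O)c(Oc2cc(Br)cc(Br)c2OC)c(Br)c(Br)c1Br
F11 | step 8 | 2,3,4-tribromo-5-(3,5-dibromo-2-methoxyphenoxy)-6-hydroxybenzoic acid | OC(=O)c1c(O)c(Oc2cc(Br)cc(Br)c2OC)c(Br)c(Br)c1Br
F12 | step 5 | 3,4-dibromo-2,5-dilithiothiophene | [Li]c1sc([Li])c(Br)c1Br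
F13 | step 5 | 3,4-dibromo-2,5-bis(trimethylsilyl)thiophene | C[Si](C)(C)c1sc([Si](C)(C)C)c(Br)c1Br
F14 | step 5 | 3,4-dibromo-2,5-bis(trimethylsilyl)thiophene 1,1-dioxide | C[Si](C)(C)C1=C(Br)C(Br)=C([Si](C)(C)C)S1(=O)=O
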